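## The problem

The target **15** is genistein (**1**) with two different five-carbon chains on ring A: a 3-methylbut-2-enyl group at C6 (C1' on the ring) and a (2S)-2-hydroxy-3-methylbut-3-enyl group at C8 (C1'' on the ring, C2'' the carbinol, C3'' the isopropenyl carbon). Rings A, B and C and all oxygens of the nucleus are already present in **1**. The work therefore lies in telling C6 from C8, two CH positions ortho or para to the same three oxygens, and in building the C8 chain. That chain holds the only stereocentre, C2'', a secondary allylic carbinol. Nothing else in the molecule is stereogenic, so its configuration must come from a reagent or catalyst. The molecule tolerates little: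

- the pyranone (ring C) is attacked at C2 by hard nucleophiles and alkaline peroxide;
- the C6 prenyl group between the 5- and 7-hydroxyls cyclises to a chroman under acid and reacts with electrophilic halogen;
- the allylic carbinol next to a 1,1-disubstituted alkene ionises in strong acid;
- hydrogenolysis is excluded by the two alkenes.

The feature that permits a short construction is the connectivity of the C8 chain. The aryl carbon C8, the two-carbon unit C1''–C2'' and the isopropenyl carbon C3'' meet at the oxygenated carbon C2''. This is the pattern left when an aryl electrophile and a migrating alkenyl group add across a vinylboron unit and boron is then exchanged for oxygen. C8 is also the last open position of ring A once C6 is blocked, so a halogen can be placed there without ambiguity.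

## Retrosynthesis

**15 ⇒ 14.** The three phenolic O–CH2OCH3 bonds are cut last, leading back to the tris(methoxymethyl) ether **14**. Acetals are preferred over benzyl ethers (hydrogenolysis would reduce both alkenes), methyl ethers (the Lewis acids needed to cleave them would cyclise the prenyl group) and silyl ethers (not safe under the fluoride and hydride conditions used earlier, and hard to keep on the chelated O5). **14** has the same skeleton but is inert to bases and organometallic reagents. The forward step must cleave three aryl acetals with acid mild enough to spare the prenyl group and the allylic carbinol.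

**14 ⇒ 13.** The C2''–O bond is traced back to a C2''–B bond in the pinacol boronate **13**. Oxidation of a carbon–boron bond proceeds with retention, so the configuration of the carbinol is stored at the boron-bearing carbon. Introducing oxygen by oxidising an alkene instead would require a choice between three alkenes. The forward step needs an oxidant that leaves the pyranone and both alkenes untouched.

**13 ⇒ 8 + 9 + 11.** Two bonds of the chain are cut at once, C8–C1'' and C2''–C3''. This gives the aryl iodide **8**, vinylboronic acid pinacol ester **9** and isopropenyllithium **11**, which is made in the flask from 2-bromopropene **10** and joined to **9** as the borate **12**. The neighbouring cuts are weaker: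

- Cutting only C8–C1'' would need a chiral five-carbon nucleophile with oxygen β to the metal, which eliminates. Reversing the polarity would need an aryl metal that the pyranone does not tolerate.
- Cutting only C1''–C2'' (an arylacetaldehyde plus an isopropenyl metal) costs two extra steps to make the aldehyde.

The three-component cut reduces the whole chain to two commodity reagents and creates the stereocentre in the same step. The forward reaction must activate the vinyl and not the isopropenyl group of **12**, induce the 1,2-shift in preference to direct alkenyl transfer, control the face of the vinyl group, and leave the pyranone alone.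

**8 ⇒ 7.** The C8–I bond is traced back to the C8–Br bond of **7** by halogen exchange. Direct iodination of a 6-prenyl isoflavone at C8 was rejected: an iodonium source would meet a trisubstituted alkene flanked by two acetal oxygens, and iodoetherification with loss of an acetal group would compete with substitution on a ring that the C4 carbonyl deactivates. Carrying an iodide at C8 through the prenylation was also rejected, because two aryl iodides cannot be told apart by palladium. The forward step must exchange bromide for iodide by a process that involves no electrophilic halogen.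

**7 ⇒ 5 + 6.** The C6–C1' bond is cut, giving the 8-bromo-6-iodo compound **5** and the prenylstannane **6**. Rearrangement routes from O-allyl ethers give mixtures of C6 and C8 products and of linear and branched chains. A cross-coupling places the chain where the iodine is. The forward step relies on the faster insertion of palladium into C–I than into C–Br and on transfer of the allyl group through its unsubstituted terminus.

**5 ⇒ 4 ⇒ 3 ⇒ 2 ⇒ 1.** The C8–Br bond, the O5 acetal, the C6–I bond and the O7 and O4' acetals are removed in turn, leading through **4**, **3** and **2** to **1**. The order carries the regiochemistry: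

- the chelated 5-OH of **1** is the least reactive hydroxyl and stays free in **2**;
- this free hydroxyl directs iodine to C6 in **3**;
- once O5 is protected (**4**), C8 is the only CH left on ring A for bromination (**5**).

Both halogens are in place before any alkene is present.

## Roads not taken

**Alternative 1: photochemical benzannulation of ring A.**

- *Cut:* all four ring-A bonds outside the pyranone, giving the pyranonyl diazo ketone A2 and the prenyl ynol silyl ether A3.
- *Forward key step:* irradiation of A2 triggers a Wolff shift (C8–C8a) to a vinylketene, which adds A3 in a [2+2] sense (C5–C6, C7–C8). Four-electron opening of the cyclobutenone and six-electron closure (C4a–C5) then give the phenol A1.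
- *Merits:* the positions of all six substituents follow from connectivity, so no site-selective halogenation is needed, and O5 and O7 emerge differentiated. In regiochemical certainty this road is better than the chosen plan.
- *Weak points:* A2 must already carry the C2'' stereocentre, so the asymmetric problem is only moved into fragment synthesis. The carbene carbon bears a CH2 group, so 1,2-hydrogen shift can compete with the Wolff shift. The 4-pyranone chromophore absorbs and can rearrange under the same light. The ketene is formed next to two alkenes. A2 and A3 each need several steps, and ring C with its aryl group must be built from scratch.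
- *Comparison:* the chosen plan sets against it a starting material (**1**) that already has all three rings, nine linear steps, and a key step that makes chain and stereocentre together. Its regiochemistry rests on the order of two halogenations, which is a smaller risk than the photochemistry of A2.

**Alternative 2: aryne annulation of ring C.**

- *Cut:* O1–C8a and C4–C4a, giving the ortho-silylaryl triflate A5 and the formylated arylacetate A6.
- *Forward key step:* CsF releases the aryne from A5. The enolate oxygen of A6 adds to the aryne carbon remote from the flanking acetal oxygen, and the resulting aryl anion closes onto the ester to give A4.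
- *Merits:* the prenyl group is placed by the symmetry of the phenol from which A5 derives, without tin and without a chelation-directed iodination. On that point this road is as good as or better than the chosen plan.
- *Weak points:* A4 is only the 6-prenyl isoflavone with C8–H. The chain and the stereocentre are untouched. To reach **8**, A4 would have to be halogenated at C8 in the presence of the prenyl alkene, which is the clash the chosen plan avoids. A5 takes several steps. The road rebuilds a ring system that can be bought.
- *Comparison:* the chosen plan has both halogens installed before any alkene exists and needs fewer operations to reach the same key-step substrate.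

**Alternative 3: rhodium-catalysed formyl C–H annulation.**

- *Cut:* C3–C4 and O1–C2, giving the hexasubstituted salicylaldehyde A8 and the aryl(trimethylsilyl)alkyne A9.
- *Forward key step:* [Cp*RhCl2]2 with Cu(OAc)2 as oxidant. Phenoxide-directed activation of the aldehyde C–H bond by trivalent rhodium, insertion of A9 with silicon at the future C2, and C–O bond formation give A7. Desilylation at C2 and two deprotections follow.
- *Merits:* ring B enters last, which suits analogue work. In modularity this road is better than the chosen plan.
- *Weak points:* A8 is the complete ring A with both chains and the stereocentre, so the key step solves none of the hard parts. Two alkenes and an allylic silyl ether must survive a copper oxidant at elevated temperature and can bind rhodium. The sense of alkyne insertion next to so hindered an aldehyde is not assured. Three steps follow the annulation.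
- *Comparison:* the chosen plan never has to make a hexasubstituted benzene, and its key step creates the stereocentre instead of carrying it.

Key step: step 7

Assumption: the (Rp,Rp) enantiomer of the ferrocenyl bisphosphine named in step 7 is taken to place boron as drawn in **13**. The substrate is achiral, so the mirror-image ligand gives the opposite sense under the same conditions and is the remedy if this assignment proves wrong.

## Route

Step 1
Reactants: 1 genistein, 5,7-dihydroxy-3-(4-hydroxyphenyl)chromen-4-one
Product: 2 5-hydroxy-7-(methoxymethoxy)-3-[4-(methoxymethoxy)phenyl]chromen-4-one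
Conditions: MOMCl (2.2 equiv), K2CO3, acetone, 0 °C to rt
Reagents that add atoms: chloromethyl methyl ether, COCCl
Why: Phenol O-alkylation; the 5-OH is hydrogen-bonded to the C4 carbonyl and is not deprotonated by carbonate, so only O7 and O4' react.

Step 2
Reactants: 2 5-hydroxy-7-(methoxymethoxy)-3-[4-(methoxymethoxy)phenyl]chromen-4-one
Product: 3 5-hydroxy-6-iodo-7-(methoxymethoxy)-3-[4-(methoxymethoxy)phenyl]chromen-4-one
Conditions: BnMe3N+ ICl2− (1.05 equiv), CaCO3, CH2Cl2/MeOH, rt, dark
Reagents that add atoms: benzyltrimethylammonium dichloroiodate, C[N+](C)(C)Cc1ccccc1.Cl[I-]Cl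
Why: Electrophilic aromatic iodination directed ortho to the free chelated 5-OH, the established selectivity for 5-hydroxy-7-alkoxy flavonoids with this reagent; CaCO3 takes up the HCl so the acetals should survive.

Step 3
Reactants: 3 5-hydroxy-6-iodo-7-(methoxymethoxy)-3-[4-(methoxymethoxy)phenyl]chromen-4-one
Product: 4 6-iodo-5,7-bis(methoxymethoxy)-3-[4-(methoxymethoxy)phenyl]chromen-4-one
Conditions: NaH, MOMCl, DMF, 0 °C to rt
Reagents that add atoms: chloromethyl methyl ether, COCCl
Why: Williamson-type O-alkylation; full deprotonation with NaH breaks the hydrogen bond to the carbonyl and lets the hindered O5 react.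

Step 4
Reactants: 4 6-iodo-5,7-bis(methoxymethoxy)-3-[4-(methoxymethoxy)phenyl]chromen-4-one
Product: 5 8-bromo-6-iodo-5,7-bis(methoxymethoxy)-3-[4-(methoxymethoxy)phenyl]chromen-4-one
Conditions: NBS (1.05 equiv), DMF, 0 °C to rt, dark
Reagents that add atoms: N-bromosuccinimide, O=C1CCC(=O)N1Br
Why: Electrophilic aromatic bromination; C8 is the only CH left on ring A and is ortho or para to three oxygens, whereas ring B has one oxygen and reacts more slowly; no alkene is present yet.

Step 5
Reactants: 5 8-bromo-6-iodo-5,7-bis(methoxymethoxy)-3-[4-(methoxymethoxy)phenyl]chromen-4-one; 6 tributyl(3-methylbut-2-enyl)stannane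
Product: 7 8-bromo-5,7-bis(methoxymethoxy)-3-[4-(methoxymethoxy)phenyl]-6-(3-methylbut-2-enyl)chromen-4-one
Conditions: 6 (1.2 equiv), Pd(PPh3)4 (5 mol %), CsF, DMF, 60 °C
Reagents that add atoms: none
Why: Stille coupling; zerovalent palladium inserts into C6–I much faster than into C8–Br, the fluoride-activated stannane transfers the allyl group, and reductive elimination at the less substituted allyl terminus should give the linear 3-methylbut-2-enyl chain.

Step 6
Reactants: 7 8-bromo-5,7-bis(methoxymethoxy)-3-[4-(methoxymethoxy)phenyl]-6-(3-methylbut-2-enyl)chromen-4-one
Product: 8 8-iodo-5,7-bis(methoxymethoxy)-3-[4-(methoxymethoxy)phenyl]-6-(3-methylbut-2-enyl)chromen-4-one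
Conditions: CuI (10 mol %), trans-N,N'-dimethylcyclohexane-1,2-diamine (20 mol %), NaI (2 equiv), 1,4-dioxane, 110 °C
Reagents that add atoms: sodium iodide, [Na+].[I-]
Why: Copper-catalysed aromatic Finkelstein exchange, driven by precipitation of NaBr from dioxane; iodide enters as a nucleophile, so the prenyl alkene never meets electrophilic iodine.

Step 7
Reactants: 8 8-iodo-5,7-bis(methoxymethoxy)-3-[4-(methoxymethoxy)phenyl]-6-(3-methylbut-2-enyl)chromen-4-one; 9 vinylboronic acid pinacol ester; 10 2-bromopropene
Product: 13 5,7-bis(methoxymethoxy)-3-[4-(methoxymethoxy)phenyl]-6-(3-methylbut-2-enyl)-8-[(2S)-3-methyl-2-(4,4,5,5-tetramethyl-1,3,2-dioxaborolan-2-yl)but-3-enyl]chromen-4-one, via isopropenyllithium 11 (not isolated), via lithium isopropenyl(vinyl)(pinacolato)borate 12 (not isolated)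
Conditions: 10 (1.5 equiv), t-BuLi (3.0 equiv), Et2O, −78 °C; 9 (1.6 equiv), −78 °C to rt; solvent exchanged for THF; then 8, Pd(OAc)2 (5 mol %), (Rp,Rp)-1,1'-bis[bis(4-methoxy-3,5-dimethylphenyl)phosphino]-2,2'-bis[(S)-(dimethylamino)(phenyl)methyl]ferrocene (6 mol %), KOTf (4 equiv), THF, 60 °C
Reagents that add atoms: none
Why: The closest known reaction type is the palladium-catalysed enantioselective conjunctive cross-coupling of bis(alkenyl)borates with aryl electrophiles, which gives α-chiral allylic boronates. Bromine–lithium exchange converts 10 into 11, which adds to boron of 9 to give the borate 12 before 8 is introduced, so no free organolithium meets the pyranone. Zerovalent palladium, formed from Pd(OAc)2 and the bisphosphine, inserts into the C8–I bond, and KOTf removes iodide (and the bromide left from the exchange) as insoluble potassium salts, leaving a cationic arylpalladium that can bind an alkene. It binds the unsubstituted vinyl group of 12, because the 1,1-disubstituted isopropenyl group is the poorer ligand for steric reasons; this activation induces the 1,2-shift of the isopropenyl group from boron to the neighbouring carbon, anti to palladium, forming C2''–C3'', and reductive elimination then forms C8–C1''. No ring closes. The new stereocentre at C2'' is set by the catalyst alone: the ferrocenyl bisphosphine selects the face of the vinyl group that palladium binds, and the anti shift fixes the configuration of the boron-bearing carbon as (S). The step needs vinyl over isopropenyl activation (secured by sterics), metallate shift over direct alkenyl transfer to palladium (favoured by the cationic bisphosphine complex and the tetracoordinate pinacol borate) and an untouched pyranone (secured by the non-basic, non-nucleophilic borate).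

Step 8
Reactants: 13 5,7-bis(methoxymethoxy)-3-[4-(methoxymethoxy)phenyl]-6-(3-methylbut-2-enyl)-8-[(2S)-3-methyl-2-(4,4,5,5-tetramethyl-1,3,2-dioxaborolan-2-yl)but-3-enyl]chromen-4-one
Product: 14 8-[(2S)-2-hydroxy-3-methylbut-3-enyl]-5,7-bis(methoxymethoxy)-3-[4-(methoxymethoxy)phenyl]-6-(3-methylbut-2-enyl)chromen-4-one
Conditions: NaBO3·4H2O, NaHCO3, THF/H2O, 0 °C to rt
Reagents that add atoms: sodium perborate tetrahydrate, [Na+].[Na+].O[B-]1(O)OO[B-](O)(O)OO1
Why: Perborate oxidation of a boronic ester; the peroxoborate adds to boron and C2'' migrates from boron to oxygen with retention and without allylic transposition, giving the (S) carbinol; at this mild pH the pyranone, a vinylogous ester, should react much more slowly than the C–B bond, and the alkenes are inert to a nucleophilic oxidant.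

Step 9
Reactants: 14 8-[(2S)-2-hydroxy-3-methylbut-3-enyl]-5,7-bis(methoxymethoxy)-3-[4-(methoxymethoxy)phenyl]-6-(3-methylbut-2-enyl)chromen-4-one
Product: 15 5,7-dihydroxy-8-[(2S)-2-hydroxy-3-methylbut-3-enyl]-3-(4-hydroxyphenyl)-6-(3-methylbut-2-enyl)chromen-4-one
Conditions: aq. HCl (3 M), MeOH, rt to 40 °C
Reagents that add atoms: none
Why: Acid-catalysed acetal exchange with methanol releases the three phenols as dimethoxymethane is formed, the usual way of unmasking prenylated phenols; the stereocentre is not involved, provided the carbinol does not ionise.

## Compound list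

1 | genistein, 5,7-dihydroxy-3-(4-hydroxyphenyl)chromen-4-one | O=c1c(-c2ccc(O)cc2)coc2cc(O)cc(O)c12 | starting material
2 | 5-hydroxy-7-(methoxymethoxy)-3-[4-(methoxymethoxy)phenyl]chromen-4-one | O=c1c(-c2ccc(OCOC)cc2)coc2cc(OCOC)cc(O)c12 | intermediate
3 | 5-hydroxy-6-iodo-7-(methoxymethoxy)-3-[4-(methoxymethoxy)phenyl]chromen-4-one | O=c1c(-c2ccc(OCOC)cc2)coc2cc(OCOC)c(I)c(O)c12 | intermediate
4 | 6-iodo-5,7-bis(methoxymethoxy)-3-[4-(methoxymethoxy)phenyl]chromen-4-one | O=c1c(-c2ccc(OCOC)cc2)coc2cc(OCOC)c(I)c(OCOC)c12 | intermediate
5 | 8-bromo-6-iodo-5,7-bis(methoxymethoxy)-3-[4-(methoxymethoxy)phenyl]chromen-4-one | O=c1c(-c2ccc(OCOC)cc2)coc2c(Br)c(OCOC)c(I)c(OCOC)c12 | intermediate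
6 | tributyl(3-methylbut-2-enyl)stannane | CC(C)=CC[Sn](CCCC)(CCCC)CCCC | starting material
7 | 8-bromo-5,7-bis(methoxymethoxy)-3-[4-(methoxymethoxy)phenyl]-6-(3-methylbut-2-enyl)chromen-4-one | CC(C)=CCc1c(OCOC)c(Br)c2occ(-c3ccc(OCOC)cc3)c(=O)c2c1OCOC | intermediate
8 | 8-iodo-5,7-bis(methoxymethoxy)-3-[4-(methoxymethoxy)phenyl]-6-(3-methylbut-2-enyl)chromen-4-one | CC(C)=CCc1c(OCOC)c(I)c2occ(-c3ccc(OCOC)cc3)c(=O)c2c1OCOC | intermediate
9 | vinylboronic acid pinacol ester, 2-ethenyl-4,4,5,5-tetramethyl-1,3,2-dioxaborolane | C=CB1OC(C)(C)C(C)(C)O1 | starting material
10 | 2-bromopropene | C=C(C)Br | starting material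
11 | isopropenyllithium, prop-1-en-2-yllithium | [Li]C(C)=C | intermediate
12 | lithium isopropenyl(vinyl)(pinacolato)borate | [Li+].C=C[B-]1(C(C)=C)OC(C)(C)C(C)(C)O1 | intermediate
13 | 5,7-bis(methoxymethoxy)-3-[4-(methoxymethoxy)phenyl]-6-(3-methylbut-2-enyl)-8-[(2S)-3-methyl-2-(4,4,5,5-tetramethyl-1,3,2-dioxaborolan-2-yl)but-3-enyl]chromen-4-one | C=C(C)[C@@H](B4OC(C)(C)C(C)(C)O4)Cc1c(OCOC)c(CC=C(C)C)c(OCOC)c2c(=O)c(-c3ccc(OCOC)cc3)coc12 | intermediate
14 | 8-[(2S)-2-hydroxy-3-methylbut-3-enyl]-5,7-bis(methoxymethoxy)-3-[4-(methoxymethoxy)phenyl]-6-(3-methylbut-2-enyl)chromen-4-one | C=C(C)[C@@H](O)Cc1c(OCOC)c(CC=C(C)C)c(OCOC)c2c(=O)c(-c3ccc(OCOC)cc3)coc12 | intermediate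
15 | 5,7-dihydroxy-8-[(2S)-2-hydroxy-3-methylbut-3-enyl]-3-(4-hydroxyphenyl)-6-(3-methylbut-2-enyl)chromen-4-one | C=C(C)[C@@H](O)Cc1c(O)c(CC=C(C)C)c(O)c2c(=O)c(-c3ccc(O)cc3)coc12 | target

## Step count and risks

Total step count: 9 (the preparation of 11 and 12 takes place in the flask of step 7). Longest linear sequence: 9 steps, from 1 to 15.

**Step 7 (key step).** The most likely failure is incomplete removal of halide, so that palladium stays neutral, does not bind the vinyl group, and either stalls or transfers an alkenyl group directly to C8. Iodide salts are more soluble in THF than bromide salts, and iodide binds divalent palladium strongly. The second risk is slow turnover or eroded facial selectivity at a carbon flanked by two oxygen substituents, which lies at the edge of the documented scope. Fallback, by carbonyl addition instead of metallate shift: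

- From 8, Stille coupling with tributyl[(Z)-2-ethoxyvinyl]stannane and Pd(PPh3)4 should give 8-[(Z)-2-ethoxyvinyl]-5,7-bis(methoxymethoxy)-3-[4-(methoxymethoxy)phenyl]-6-(3-methylbut-2-enyl)chromen-4-one F1.
- Brief treatment with dilute aqueous HCl in THF at 0 °C (enol ethers hydrolyse much faster than aryl acetals) should give the arylacetaldehyde 2-[5,7-bis(methoxymethoxy)-3-[4-(methoxymethoxy)phenyl]-6-(3-methylbut-2-enyl)-4-oxochromen-8-yl]acetaldehyde F2.
- A Nozaki–Hiyama–Kishi addition of 10 (CrCl2, catalytic NiCl2, a chiral oxazoline sulfonamide ligand) is selective for aldehydes over the pyranone and would give the carbinol. The route is rejoined at 14.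

**Step 6.** The exchange may stop short at a di-ortho-substituted carbon, because it is an equilibrium held only by the insolubility of NaBr. The secondary diamine may also add to C2 of the pyranone at 110 °C. Fallback: omit the exchange and submit bromide 7 directly to the conditions of step 7. Aryl bromides with a triflate salt as scavenger are the halide class best documented for this coupling. The route is rejoined at 13, and no new compound is made (F0).

**Step 5.** Allyl transfer may lose regiocontrol and couple through the substituted terminus to give the branched 1,1-dimethylallyl isomer. Palladium may also begin to insert into C8–Br if the reaction has to be forced. Fallback, in two steps without regiochemical ambiguity: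

- From 5, Stille coupling with allyltributylstannane under the same catalyst should give 8-bromo-5,7-bis(methoxymethoxy)-3-[4-(methoxymethoxy)phenyl]-6-(prop-2-enyl)chromen-4-one F3.
- Cross-metathesis of F3 with 2-methylbut-2-ene and second-generation Grubbs catalyst would give 7, where the route is rejoined.

**Step 9.** Acid may cyclise the C6 prenyl group onto the freed 5- or 7-hydroxyl, or solvolyse the allylic carbinol, before the third acetal is cleaved. Fallback, by reversing the order of the last two operations:

- From 13, the acetals are removed under the same acid at the boronate stage, where no ionisable carbinol exists. This should give 5,7-dihydroxy-3-(4-hydroxyphenyl)-6-(3-methylbut-2-enyl)-8-[(2S)-3-methyl-2-(4,4,5,5-tetramethyl-1,3,2-dioxaborolan-2-yl)but-3-enyl]chromen-4-one F4.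
- Perborate oxidation as in step 8 is then the final step. Under its mildly basic conditions the phenoxide form also makes the pyranone less electrophilic. The route is rejoined at 15.

## Further compounds

F1 | step 7 | 8-[(Z)-2-ethoxyvinyl]-5,7-bis(methoxymethoxy)-3-[4-(methoxymethoxy)phenyl]-6-(3-methylbut-2-enyl)chromen-4-one | CCO/C=C\c1c(OCOC)c(CC=C(C)C)c(OCOC)c2c(=O)c(-c3ccc(OCOC)cc3)coc12
F2 | step 7 | 2-[5,7-bis(methoxymethoxy)-3-[4-(methoxymethoxy)phenyl]-6-(3-methylbut-2-enyl)-4-oxochromen-8-yl]acetaldehyde | O=CCc1c(OCOC)c(CC=C(C)C)c(OCOC)c2c(=O)c(-c3ccc(OCOC)cc3)coc12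
F0 | step 6 | none | none
F3 | step 5 | 8-bromo-5,7-bis(methoxymethoxy)-3-[4-(methoxymethoxy)phenyl]-6-(prop-2-enyl)chromen-4-one | C=CCc1c(OCOC)c(Br)c2occ(-c3ccc(OCOC)cc3)c(=O)c2c1OCOC
F4 | step 9 | 5,7-dihydroxy-3-(4-hydroxyphenyl)-6-(3-methylbut-2-enyl)-8-[(2S)-3-methyl-2-(4,4,5,5-tetramethyl-1,3,2-dioxaborolan-2-yl)but-3-enyl]chromen-4-one | C=C(C)[C@@H](B4OC(C)(C)C(C)(C)O4)Cc1c(O)c(CC=C(C)C)c(O)c2c(=O)c(-c3ccc(O)cc3)coc12
A1 | alternative 1 | 8-[(2S)-2-(tert-butyldimethylsilyloxy)-3-methylbut-3-enyl]-3-[4-(tert-butyldimethylsilyloxy)phenyl]-5-hydroxy-6-(3-methylbut-2-enyl)-7-(triisopropylsilyloxy)chromen-4-one | C=C(C)[C@@H](O[Si](C)(C)C(C)(C)C)Cc1c(O[Si](C(C)C)(C(C)C)C(C)C)c(CC=C(C)C)c(O)c2c(=O)c(-c3ccc(O[Si](C)(C)C(C)(C)C)cc3)coc12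
A2 | alternative 1 | 5-[4-(tert-butyldimethylsilyloxy)phenyl]-2-[(4S)-4-(tert-butyldimethylsilyloxy)-2-diazo-5-methylhex-5-enoyl]pyran-4-one | C=C(C)[C@@H](O[Si](C)(C)C(C)(C)C)CC(=[N+]=[N-])C(=O)c1cc(=O)c(-c2ccc(O[Si](C)(C)C(C)(C)C)cc2)co1
A3 | alternative 1 | triisopropyl[(5-methylhex-4-en-1-ynyl)oxy]silane | CC(C)=CCC#CO[Si](C(C)C)(C(C)C)C(C)C
A4 | alternative 2 | 5,7-bis(methoxymethoxy)-3-[4-(methoxymethoxy)phenyl]-6-(3-methylbut-2-enyl)chromen-4-one | CC(C)=CCc1c(OCOC)cc2occ(-c3ccc(OCOC)cc3)c(=O)c2c1OCOC
A5 | alternative 2 | 3,5-bis(methoxymethoxy)-4-(3-methylbut-2-enyl)-2-(trimethylsilyl)phenyl trifluoromethanesulfonate | CC(C)=CCc1c(OCOC)cc(OS(=O)(=O)C(F)(F)F)c([Si](C)(C)C)c1OCOC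
A6 | alternative 2 | methyl 2-[4-(methoxymethoxy)phenyl]-3-oxopropanoate | COC(=O)C(C=O)c1ccc(OCOC)cc1
A7 | alternative 3 | 8-[(2S)-2-(tert-butyldimethylsilyloxy)-3-methylbut-3-enyl]-5,7-bis(methoxymethoxy)-3-[4-(methoxymethoxy)phenyl]-6-(3-methylbut-2-enyl)-2-(trimethylsilyl)chromen-4-one | C=C(C)[C@@H](O[Si](C)(C)C(C)(C)C)Cc1c(OCOC)c(CC=C(C)C)c(OCOC)c2c(=O)c(-c3ccc(OCOC)cc3)c([Si](C)(C)C)oc12
A8 | alternative 3 | 3-[(2S)-2-(tert-butyldimethylsilyloxy)-3-methylbut-3-enyl]-2-hydroxy-4,6-bis(methoxymethoxy)-5-(3-methylbut-2-enyl)benzaldehyde | C=C(C)[C@@H](O[Si](C)(C)C(C)(C)C)Cc1c(OCOC)c(CC=C(C)C)c(OCOC)c(C=O)c1O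
A9 | alternative 3 | {[4-(methoxymethoxy)phenyl]ethynyl}trimethylsilane | COCOc1ccc(C#C[Si](C)(C)C)cc1
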